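# Proposed total synthesis of (1S,3S,3aR,4R,5R,7aR)-3,4,5-triethyl-5-[(1E,3E)-2-ethyl-4-phenylbuta-1,3-dien-1-yl]-1,7-dimethyl-2-oxo-2,3,3a,4,5,7a-hexahydro-1H-indene-4-carboxylic acid (19)

Atom labels C1–C7a below are those of the indene name of the target.

## The problem

The target is a trans-fused hexahydroindenone: a cyclohexene (C3a, C4, C5, C6=C7, C7a) fused to a cyclopentanone (C1, C2=O, C3, C3a, C7a), with six contiguous stereocentres. The hardest feature is the C4–C5 bond. It joins two fully substituted carbons (C4: ethyl and CO2H; C5: ethyl and the dienyl chain) whose ethyl groups are cis, and both must be related to the trans ring fusion (H-3a, H-7a). C1 and C3 are the enolisable α-carbons of the ketone. In the target each alkyl group is trans to its ring neighbour, the thermodynamically preferred arrangement, so these two centres can be left to equilibration but cannot be used as control elements. C3a, C7a, C4 and C5 cannot be corrected once set. The (1E,3E)-2-ethyl-4-phenylbutadienyl chain will not survive acid, radicals or hydrometalation, and an ester on the quaternary C4 next to quaternary C5 could hardly be hydrolysed at the end.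

The feature that makes the key step possible: the carboxyl carbon, C4, C5 and the ring alkene C6=C7 form a γ,δ-unsaturated acid, and C7 is tied back to C4 through C7a and C3a. The retro-[3,3] shift therefore gives a six-membered lactone with its oxygen on C7, in which one C–O stereocentre and one alkene geometry encode both quaternary centres. A second feature is a hidden glutarate: C3a is flanked by two identical ethyl-bearing carbons that each carry a carbonyl (C3–C2=O and C4–CO2H).

## Retrosynthesis

**19 ⇒ 17 + 18.** The bond between the ethyl-bearing alkene carbon and the styryl group is cut, together with the vinylic C–H, which leads back to the but-1-ynyl compound 17 and styrylboronic acid 18. Installing the diene last keeps it away from the radical and strong-base steps. The alkyne is a slim, non-ionising placeholder on C5 during the key step. The forward reaction must add H and styryl syn, with styryl on the carbon remote from the quaternary centre.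

**17 ⇒ 15.** The C1–C2 bond (ketone carbon to the methyl-bearing carbon) is cut: an acyl radical from selenoester 15 closes onto a vinyl group on C7a, and the terminal CH2 becomes the C1 methyl group. The five-membered ring has to be closed after the key step. In the boat transition state of the rearrangement the substituents on C3a and C7a are held anti (dihedral angle well above 100°), which a trans-fused cyclopentane cannot span. A vinyl group is inert and non-acidic under the enolisation conditions. C1 and C3 are set afterwards by equilibration.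

**15 ⇒ 14.** Functional-group change only: the methyl ester of the side arm becomes the selenoester; the acid on C4 stays free.

**14 ⇒ 11 (key disconnection).** The C4–C5 bond is cut by a retro-Ireland–Claisen shift, which opens the cyclohexene to δ-lactone 11 (oxygen on the future C7, alkene moved out of the ring). This is preferred to the Diels–Alder cut because all the information for two quaternary centres is held in one carbinol centre, an E-alkene and a ring-fixed ketene acetal. Precursor 11 has no quaternary carbon–carbon bond and no carbocycle. The forward reaction must pass through a boat transition state and must beat ionisation at the tertiary allylic C–O bond.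

**11 ⇒ 10.** Two C–ethyl bonds are cut (lactone α-carbon and arm α-carbon). Neither new centre needs control: one becomes sp2 in the key step, the other is equilibrated in step 8.

**10 ⇒ 3 + 8.** The lactone C–O bond and the bond between the carbinol carbon (future C7) and the future C7a are cut. This leads to methyl ketone 3 and the achiral (Z)-allylboronate 8, which carries the hidden glutarate. A closed chair allylboration sets the carbinol centre and C7a together. Lactonisation then selects one of two diastereotopic arms and so sets C3a without a separate operation.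

**8 ⇒ 6 + 7, 6 ⇒ 4 + 5, 3 ⇒ 1 + 2.** Boronate 8 comes from Z-selective cross-metathesis of 3-vinylglutarate 6 with allylboronate 7. Glutarate 6 comes from conjugate vinylation of dimethyl glutaconate 4 with 5. Enynone 3 comes from syn-addition of but-1-yne 2 across hex-3-yn-2-one 1, which fixes the alkene geometry in one step.

## Roads not taken

Alternative 1: Intramolecular Diels–Alder reaction, the obvious cut of C3a–C7a and C4–C5 at once, from linear pentaenone acid A1. The forward key step is cycloaddition of the C7–C10 diene of A1 onto its C2=C3 enoate. In A1 all stereochemical information sits in two α-carbons of a ketone, one of them also allylic, so epimerisation and conjugation threaten before the cycloaddition. Both quaternary centres must arise from a fully substituted diene terminus and a trisubstituted dienophile, with endo/exo and facial selectivity resting on that labile tether. A1 also needs a long linear assembly of four stereodefined trisubstituted alkenes. The chosen plan stores the information in one robust C–O centre and needs no polyene.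

Alternative 2: Pauson–Khand reaction of enyne A2, cutting C3a–C7a, C1–C2 and C2–C3. The forward key step would form the cyclopentenone and close the six-membered ring in one [2+2+1] event. A2 already contains both quaternary carbons in an open chain, so the hardest bond would have to be made first, without a ring to fix the geometry of a tetrasubstituted enolate. The cycloaddition would use a 1,2-disubstituted alkene, and H-7a would have to be added afterwards by a regio- and trans-selective reduction of a dienone. The chosen plan makes the C4–C5 bond and the ring together and never has an sp2 ring-fusion carbon.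

Alternative 3: Stepwise construction on a preformed bicyclic enone: methyl addition gives tertiary allylic alcohol A3, and an Eschenmoser–Claisen rearrangement cuts the C5–side-chain bond with allylic transposition. The forward key step delivers a CH2CONMe2 unit to C5 and moves the alkene to C6=C7. The quaternary centres are then made one at a time, and the C7 carbinol must be set 1,4 to C4 with no good bias. The amide must be rebuilt into the E,E-dienyl chain at a neopentyl position, and a hindered ester on C4 must be cleaved at the end. The chosen plan forms both centres in one event and releases the acid free.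

Key step: step 6

## Route

Assumption: (S)-3,3′-dibromo-BINOL is taken to give the (3S,4S) adduct 9 in step 4; if the facial sense is the reverse, the (R)-catalyst is used and nothing else changes.

Step 1
Reactants: 1 hex-3-yn-2-one; 2 but-1-yne
Product: 3 (3E)-4-ethyloct-3-en-5-yn-2-one
Conditions: Pd(OAc)2 (3 mol %), tris(2,6-dimethoxyphenyl)phosphine (3 mol %), THF, rt, sealed vessel
Reagents that add atoms: none
Why: Palladium-catalysed syn-hydroalkynylation of an ynone (alkyne–alkyne cross-addition): the alkynyl group adds to the β-carbon and hydrogen to the α-carbon from the same side, so acetyl ends up cis to ethyl and trans to butynyl (E), the geometry that later fixes C5.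

Step 2
Reactants: 4 dimethyl (2E)-pent-2-enedioate; 5 potassium ethenyltrifluoroborate
Product: 6 dimethyl 3-ethenylpentanedioate
Conditions: [Rh(cod)Cl]2 (2.5 mol %), dioxane/H2O (10:1), 90 °C
Reagents that add atoms: none
Why: Rhodium-catalysed 1,4-addition of an alkenylboron reagent to an enoate (Hayashi–Miyaura type); the product is achiral because C3 carries two identical acetate arms, so no chiral ligand is needed.

Step 3
Reactants: 6 dimethyl 3-ethenylpentanedioate; 7 4,4,5,5-tetramethyl-2-(prop-2-en-1-yl)-1,3,2-dioxaborolane
Product: 8 dimethyl 3-[(1Z)-3-(4,4,5,5-tetramethyl-1,3,2-dioxaborolan-2-yl)prop-1-en-1-yl]pentanedioate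
Conditions: Mo(N-1-adamantyl)(CHCMe2Ph)(2,5-Me2C4H2N)[O-2,6-(2,4,6-Me3C6H2)2C6H3] (5 mol %), benzene, rt, reduced pressure
Reagents that add atoms: none
Why: Z-selective olefin cross-metathesis with an allylboronate on a molybdenum monoaryloxide pyrrolide alkylidene; the large aryloxide forces both metallacyclobutane substituents to the same side, which gives the cis-γ-substituted allylboronate that step 4 requires.

Step 4
Reactants: 3 (3E)-4-ethyloct-3-en-5-yn-2-one; 8 dimethyl 3-[(1Z)-3-(4,4,5,5-tetramethyl-1,3,2-dioxaborolan-2-yl)prop-1-en-1-yl]pentanedioate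
Product: 10 methyl 2-[(2S,3S,4R)-3-ethenyl-2-[(1E)-2-ethylhex-1-en-3-yn-1-yl]-2-methyl-6-oxooxan-4-yl]acetate, via hydroxy diester 9 (not isolated)
Conditions: (S)-3,3′-Br2-BINOL (15 mol %), t-BuOH, 4 Å MS, PhMe, rt; aq. NaHCO3; then DBU (0.2 equiv), PhMe, 60 °C
Reagents that add atoms: none
Why: Chiral biphenol-catalysed allylboration of a methyl ketone through a closed Zimmerman–Traxler chair: alkenyl equatorial, methyl axial and the Z-γ-substituent axial place the new vinyl group cis to methyl, while the catalyst selects the ketone face. Reversible base-mediated lactonisation then picks the diastereotopic acetate arm that leaves the other arm trans-diequatorial to vinyl, which sets the oxane C4 (future C3a) centre.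

Step 5
Reactants: 10 methyl 2-[(2S,3S,4R)-3-ethenyl-2-[(1E)-2-ethylhex-1-en-3-yn-1-yl]-2-methyl-6-oxooxan-4-yl]acetate
Product: 11 methyl 2-[(2S,3S,4R)-3-ethenyl-5-ethyl-2-[(1E)-2-ethylhex-1-en-3-yn-1-yl]-2-methyl-6-oxooxan-4-yl]butanoate (epimers at oxane C5 and butanoate C2)
Conditions: LiN(iPr)2 (2.2 equiv), THF, −78 °C; EtI (3 equiv), DMPU, −78 → −20 °C
Reagents that add atoms: iodoethane, CCI
Why: Double enolate alkylation of the bis-enolate (lactone α-carbon and acetate arm), one ethyl group each; the two new centres may form as mixtures because the lactone α-carbon becomes a planar ketene acetal in step 6 and the arm α-carbon is equilibrated in step 8.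

Step 6
Reactants: 11 methyl 2-[(2S,3S,4R)-3-ethenyl-5-ethyl-2-[(1E)-2-ethylhex-1-en-3-yn-1-yl]-2-methyl-6-oxooxan-4-yl]butanoate
Product: 14 (1R,2R,5S,6R)-2-(but-1-yn-1-yl)-5-ethenyl-1,2-diethyl-6-(1-methoxy-1-oxobutan-2-yl)-4-methylcyclohex-3-ene-1-carboxylic acid (epimers at the butanoate α-carbon), via bis(silyl ketene acetal) 12 (not isolated), via silyl ester 13 (not isolated)
Conditions: Me3SiCl (4 equiv), LiN(iPr)2 (3 equiv), THF, −78 °C → rt; PhMe, 110 °C; then 1 M HCl, THF
Reagents that add atoms: none
Why: Ireland–Claisen rearrangement in its ring-contracting lactone-enolate mode, the reaction type known for 6-alkenyl δ-lactones and 6-alkenyl-1,4-dioxan-2-ones: O-silylation gives 12 (the side-chain ketene acetal is a spectator), and on heating the oxane O1–C2 bond breaks while oxane C5 bonds to C2′ of the hexenynyl group in a concerted suprafacial [3,3] shift to give silyl ester 13. The cyclohexene is closed by this single pericyclic C–C bond formation through a boat transition state shaped like bicyclo[2.2.2]octane (bridgeheads oxane C2 and C5), the only geometry the lactone ring allows. C1 of 14 is controlled by the carbinol stereocentre (oxane C2), because the alkenyl group can reach only the ketene-acetal face on its own side, a 1,4-transfer of chirality across the ring. C2 of 14 is controlled by the E geometry of the alkene: in the boat the ethyl group cis to the carbinol carbon must point over the lactone ring, so it ends up cis to the C1 ethyl group and the butynyl group cis to the carboxyl. The geometry of the fully substituted ketene acetal, usually the weak point when this rearrangement builds a quaternary α-carbon, is fixed by the ring. C5 and C6 of 14 are carried over unchanged and, because vinyl is trans to the migrating alkenyl group and the ester arm trans to vinyl, they emerge with the relative configuration of the target. The step needs the [3,3] shift to outrun ionisation or elimination at the tertiary allylic C–O bond, which the non-polar acid-free medium and the slim alkynyl substituent on the migrating terminus should secure. Aqueous acid cleaves the silyl ester, so the hindered acid is obtained free.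

Step 7
Reactants: 14 (1R,2R,5S,6R)-2-(but-1-yn-1-yl)-5-ethenyl-1,2-diethyl-6-(1-methoxy-1-oxobutan-2-yl)-4-methylcyclohex-3-ene-1-carboxylic acid
Product: 15 (1R,2R,5S,6R)-2-(but-1-yn-1-yl)-5-ethenyl-1,2-diethyl-4-methyl-6-[1-oxo-1-(phenylselanyl)butan-2-yl]cyclohex-3-ene-1-carboxylic acid (epimers at the butanoyl α-carbon)
Conditions: Me2AlSePh (from Me3Al and PhSeH, 3 equiv), CH2Cl2, 0 °C → rt; aq. HCl
Reagents that add atoms: dimethylaluminium benzeneselenolate, C[Al](C)[Se]c1ccccc1
Why: Direct conversion of a methyl ester into a selenol ester by an aluminium selenolate; the acid on the quaternary carbon is only deprotonated to an aluminium carboxylate and returns on work-up.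

Step 8
Reactants: 15 (1R,2R,5S,6R)-2-(but-1-yn-1-yl)-5-ethenyl-1,2-diethyl-4-methyl-6-[1-oxo-1-(phenylselanyl)butan-2-yl]cyclohex-3-ene-1-carboxylic acid
Product: 17 (1S,3S,3aR,4R,5R,7aR)-5-(but-1-yn-1-yl)-3,4,5-triethyl-1,7-dimethyl-2-oxo-2,3,3a,4,5,7a-hexahydro-1H-indene-4-carboxylic acid, via C1/C3-epimeric ketone mixture 16 (not isolated)
Conditions: Bu3SnH (1.3 equiv), AIBN (0.1 equiv), PhH (0.05 M), 80 °C; then DBU, PhMe, 60 °C
Reagents that add atoms: none
Why: Acyl radical 5-exo-trig cyclisation in a stannane chain: the acyl radical adds to the internal carbon of the trans-disposed vinyl group, closing the cyclopentanone trans-fused and turning the terminal CH2 into the C1 methyl group. DBU then equilibrates both ketone α-carbons to the all-trans arrangement (methyl trans to C7, ethyl trans to C4), the expected thermodynamic minimum.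

Step 9
Reactants: 17 (1S,3S,3aR,4R,5R,7aR)-5-(but-1-yn-1-yl)-3,4,5-triethyl-1,7-dimethyl-2-oxo-2,3,3a,4,5,7a-hexahydro-1H-indene-4-carboxylic acid; 18 [(E)-2-phenylethenyl]boronic acid
Product: 19 (1S,3S,3aR,4R,5R,7aR)-3,4,5-triethyl-5-[(1E,3E)-2-ethyl-4-phenylbuta-1,3-dien-1-yl]-1,7-dimethyl-2-oxo-2,3,3a,4,5,7a-hexahydro-1H-indene-4-carboxylic acid
Conditions: Pd(PPh3)4 (5 mol %), AcOH (0.2 equiv), dioxane, 80 °C
Reagents that add atoms: none
Why: Palladium-catalysed syn-hydroalkenylation of an internal alkyne with an alkenylboronic acid (hydropalladation, transmetalation, reductive elimination): palladium adds to the ethyl-bearing carbon remote from the quaternary centre and is replaced by styryl with retention, which gives the E trisubstituted alkene with styryl trans to the ring. Ketone and free acid are tolerated, and the α-centres already sit in their thermodynamic configuration.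

## Compound list

1 | hex-3-yn-2-one | CC(=O)C#CCC | starting material
2 | but-1-yne | CCC#C | starting material
3 | (3E)-4-ethyloct-3-en-5-yn-2-one | CC(=O)/C=C(CC)/C#CCC | intermediate
4 | dimethyl (2E)-pent-2-enedioate | COC(=O)/C=C/CC(=O)OC | starting material
5 | potassium ethenyltrifluoroborate | [K+].C=C[B-](F)(F)F | starting material
6 | dimethyl 3-ethenylpentanedioate | COC(=O)CC(C=C)CC(=O)OC | intermediate
7 | 4,4,5,5-tetramethyl-2-(prop-2-en-1-yl)-1,3,2-dioxaborolane | C=CCB1OC(C)(C)C(C)(C)O1 | starting material
8 | dimethyl 3-[(1Z)-3-(4,4,5,5-tetramethyl-1,3,2-dioxaborolan-2-yl)prop-1-en-1-yl]pentanedioate | COC(=O)CC(CC(=O)OC)/C=C\CB1OC(C)(C)C(C)(C)O1 | intermediate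
9 | dimethyl 3-[(3S,4S,5E)-6-ethyl-4-hydroxy-4-methyldeca-1,5-dien-7-yn-3-yl]pentanedioate | O[C@](C)(/C=C(CC)/C#CCC)[C@@H](C=C)C(CC(=O)OC)CC(=O)OC | intermediate
10 | methyl 2-[(2S,3S,4R)-3-ethenyl-2-[(1E)-2-ethylhex-1-en-3-yn-1-yl]-2-methyl-6-oxooxan-4-yl]acetate | O=C1O[C@](C)(/C=C(CC)/C#CCC)[C@@H](C=C)[C@H](CC(=O)OC)C1 | intermediate
11 | methyl 2-[(2S,3S,4R)-3-ethenyl-5-ethyl-2-[(1E)-2-ethylhex-1-en-3-yn-1-yl]-2-methyl-6-oxooxan-4-yl]butanoate, epimers at oxane C5 and butanoate C2 | O=C1O[C@](C)(/C=C(CC)/C#CCC)[C@@H](C=C)[C@H](C(CC)C(=O)OC)C1CC | intermediate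
12 | bis(trimethylsilyl ketene acetal) of 11 (lactone and ester arm) | C[Si](C)(C)OC=1O[C@](C)(/C=C(CC)/C#CCC)[C@@H](C=C)[C@H](C(CC)=C(OC)O[Si](C)(C)C)C=1CC | intermediate
13 | trimethylsilyl ester of 14 carrying the side-chain silyl ketene acetal | CCC#C[C@@]1(CC)C=C(C)[C@@H](C=C)[C@H](C(CC)=C(OC)O[Si](C)(C)C)[C@@]1(CC)C(=O)O[Si](C)(C)C | intermediate
14 | (1R,2R,5S,6R)-2-(but-1-yn-1-yl)-5-ethenyl-1,2-diethyl-6-(1-methoxy-1-oxobutan-2-yl)-4-methylcyclohex-3-ene-1-carboxylic acid, epimers at the butanoate α-carbon | CCC#C[C@@]1(CC)C=C(C)[C@@H](C=C)[C@H](C(CC)C(=O)OC)[C@@]1(CC)C(=O)O | intermediate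
15 | (1R,2R,5S,6R)-2-(but-1-yn-1-yl)-5-ethenyl-1,2-diethyl-4-methyl-6-[1-oxo-1-(phenylselanyl)butan-2-yl]cyclohex-3-ene-1-carboxylic acid, epimers at the butanoyl α-carbon | CCC#C[C@@]1(CC)C=C(C)[C@@H](C=C)[C@H](C(CC)C(=O)[Se]c2ccccc2)[C@@]1(CC)C(=O)O | intermediate
16 | (3aR,4R,5R,7aR)-5-(but-1-yn-1-yl)-3,4,5-triethyl-1,7-dimethyl-2-oxo-2,3,3a,4,5,7a-hexahydro-1H-indene-4-carboxylic acid, epimers at C1 and C3 | CCC#C[C@@]1(CC)C=C(C)[C@@H]2[C@H](C(CC)C(=O)C2C)[C@@]1(CC)C(=O)O | intermediate
17 | (1S,3S,3aR,4R,5R,7aR)-5-(but-1-yn-1-yl)-3,4,5-triethyl-1,7-dimethyl-2-oxo-2,3,3a,4,5,7a-hexahydro-1H-indene-4-carboxylic acid | CCC#C[C@@]1(CC)C=C(C)[C@@H]2[C@H]([C@H](CC)C(=O)[C@H]2C)[C@@]1(CC)C(=O)O | intermediate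
18 | [(E)-2-phenylethenyl]boronic acid | OB(O)/C=C/c1ccccc1 | starting material
19 | (1S,3S,3aR,4R,5R,7aR)-3,4,5-triethyl-5-[(1E,3E)-2-ethyl-4-phenylbuta-1,3-dien-1-yl]-1,7-dimethyl-2-oxo-2,3,3a,4,5,7a-hexahydro-1H-indene-4-carboxylic acid | CCC(/C=C/c1ccccc1)=C\[C@@]1(CC)C=C(C)[C@@H]2[C@H]([C@H](CC)C(=O)[C@H]2C)[C@@]1(CC)C(=O)O | target

## Step count and least certain steps

Total: 9 steps. Longest linear sequence: 8 steps (4 → 6 → 8 → 10 → 11 → 14 → 15 → 17 → 19, steps 2 to 9); ketone 3 is made in one step and joins at step 4.

**Step 6 (key step).** The α-ethyl lactone may be enolised only in part, or the boat transition state may be slowed by the 1,3-contact between the alkene ethyl group and the branched arm on the neighbouring carbon. Elimination or ionisation at the tertiary allylic C–O bond could then take over on prolonged heating. Fallback, setting out from 10 and returning at 14: the two ethylations are separated so that the rearrangement runs on a less crowded substrate. Lactone 10 is ethylated once at the lactone α-carbon, the more acidic position (LiN(iPr)2, 1.05 equiv, then EtI), to give methyl 2-[(2S,3S,4S)-3-ethenyl-5-ethyl-2-[(1E)-2-ethylhex-1-en-3-yn-1-yl]-2-methyl-6-oxooxan-4-yl]acetate F1. Its silyl ketene acetal is rearranged as in step 6 to (1R,2R,5S,6S)-2-(but-1-yn-1-yl)-5-ethenyl-1,2-diethyl-6-(2-methoxy-2-oxoethyl)-4-methylcyclohex-3-ene-1-carboxylic acid F2, whose arm is unbranched. Deprotonation of F2 to the carboxylate ester enolate (LiN(iPr)2, 2.2 equiv) and alkylation with EtI then give 14.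

**Step 4.** The hindered (Z)-γ-substituted pinacol boronate may add only slowly to the ketone under diol catalysis, with erosion of facial selectivity or of the syn-type diastereoselectivity through background reaction. Fallback, from 8 and returning at 10: 8 is converted with KHF2 into potassium trifluoro[(2Z)-4-(1,5-dimethoxy-1,5-dioxopentan-3-yl)but-2-en-1-yl]borate F3. F3 adds to 3 under BF3·OEt2 through the same closed transition state, and lactonisation as in step 4 gives 10 as a racemate together with its enantiomer, methyl 2-[(2R,3R,4S)-3-ethenyl-2-[(1E)-2-ethylhex-1-en-3-yn-1-yl]-2-methyl-6-oxooxan-4-yl]acetate F4. Compound 10 is then separated by preparative chromatography on a chiral stationary phase.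

**Step 8.** The α-branched acyl radical may lose CO, the cyclised radical may close 6-endo or ring-expand at low stannane concentration, and stannyl radicals may add to the alkyne. Fallback, from 14 and returning at 16: the ester of 14 is reduced with iBu2AlH at −78 °C to (1R,2R,5S,6R)-2-(but-1-yn-1-yl)-5-ethenyl-1,2-diethyl-4-methyl-6-(1-oxobutan-2-yl)cyclohex-3-ene-1-carboxylic acid F5. A SmI2/HMPA/t-BuOH ketyl–olefin cyclisation onto the vinyl group gives (3aR,4R,5R,7aR)-5-(but-1-yn-1-yl)-3,4,5-triethyl-2-hydroxy-1,7-dimethyl-2,3,3a,4,5,7a-hexahydro-1H-indene-4-carboxylic acid F6 as a mixture of C1, C2 and C3 epimers. Dess–Martin oxidation gives 16, which is equilibrated with DBU to 17 as in step 8.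

**Step 9.** Hydropalladation of the alkyne next to the quaternary carbon may be slow or regio-unselective, and protodeboronation of 18 may compete. Fallback, from 17 and returning at 19: palladium-catalysed hydrostannation (Bu3SnH, PdCl2(PPh3)2, THF) places tin on the ethyl-bearing carbon to give (1S,3S,3aR,4R,5R,7aR)-3,4,5-triethyl-1,7-dimethyl-2-oxo-5-[(1E)-2-(tributylstannyl)but-1-en-1-yl]-2,3,3a,4,5,7a-hexahydro-1H-indene-4-carboxylic acid F7. Stille coupling of F7 with [(E)-2-bromoethenyl]benzene (Pd2(dba)3, AsPh3, NMP) gives 19.

## Further compounds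

F1 | step 6 | methyl 2-[(2S,3S,4S)-3-ethenyl-5-ethyl-2-[(1E)-2-ethylhex-1-en-3-yn-1-yl]-2-methyl-6-oxooxan-4-yl]acetate (epimers at oxane C5) | O=C1O[C@](C)(/C=C(CC)/C#CCC)[C@@H](C=C)[C@H](CC(=O)OC)C1CC
F2 | step 6 | (1R,2R,5S,6S)-2-(but-1-yn-1-yl)-5-ethenyl-1,2-diethyl-6-(2-methoxy-2-oxoethyl)-4-methylcyclohex-3-ene-1-carboxylic acid | CCC#C[C@@]1(CC)C=C(C)[C@@H](C=C)[C@H](CC(=O)OC)[C@@]1(CC)C(=O)O
F3 | step 4 | potassium trifluoro[(2Z)-4-(1,5-dimethoxy-1,5-dioxopentan-3-yl)but-2-en-1-yl]borate | [K+].COC(=O)CC(CC(=O)OC)/C=C\C[B-](F)(F)F
F4 | step 4 | methyl 2-[(2R,3R,4S)-3-ethenyl-2-[(1E)-2-ethylhex-1-en-3-yn-1-yl]-2-methyl-6-oxooxan-4-yl]acetate | O=C1O[C@@](C)(/C=C(CC)/C#CCC)[C@H](C=C)[C@@H](CC(=O)OC)C1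
F5 | step 8 | (1R,2R,5S,6R)-2-(but-1-yn-1-yl)-5-ethenyl-1,2-diethyl-4-methyl-6-(1-oxobutan-2-yl)cyclohex-3-ene-1-carboxylic acid (epimers at the butanal α-carbon) | CCC#C[C@@]1(CC)C=C(C)[C@@H](C=C)[C@H](C(CC)C=O)[C@@]1(CC)C(=O)O
F6 | step 8 | (3aR,4R,5R,7aR)-5-(but-1-yn-1-yl)-3,4,5-triethyl-2-hydroxy-1,7-dimethyl-2,3,3a,4,5,7a-hexahydro-1H-indene-4-carboxylic acid (epimers at C1, C2 and C3) | CCC#C[C@@]1(CC)C=C(C)[C@@H]2[C@H](C(CC)C(O)C2C)[C@@]1(CC)C(=O)O
F7 | step 9 | (1S,3S,3aR,4R,5R,7aR)-3,4,5-triethyl-1,7-dimethyl-2-oxo-5-[(1E)-2-(tributylstannyl)but-1-en-1-yl]-2,3,3a,4,5,7a-hexahydro-1H-indene-4-carboxylic acid | CC/C(=C\[C@@]1(CC)C=C(C)[C@@H]2[C@H]([C@H](CC)C(=O)[C@H]2C)[C@@]1(CC)C(=O)O)[Sn](CCCC)(CCCC)CCCC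
A1 | alternative 1 | (2E,4S,6S,7E,9E,11E,13E)-2,4,10,12-tetraethyl-6,8-dimethyl-5-oxo-14-phenyltetradeca-2,7,9,11,13-pentaenoic acid | CCC(/C=C/c1ccccc1)=C\C(CC)=C\C(C)=C\[C@H](C)C(=O)[C@@H](CC)/C=C(\CC)C(=O)O
A2 | alternative 2 | methyl (2R,3R,4Z)-3-(but-1-yn-1-yl)-2-[(1E)-but-1-en-1-yl]-2,3-diethyl-5-methyloct-4-en-6-ynoate | CC#C/C(C)=C\[C@](CC)(C#CCC)[C@@](CC)(/C=C/CC)C(=O)OC
A3 | alternative 3 | methyl (1S,3S,3aR,4R,7S,7aR)-3,4,5-triethyl-7-hydroxy-1,7-dimethyl-2-oxo-2,3,3a,4,7,7a-hexahydro-1H-indene-4-carboxylate | COC(=O)[C@@]1(CC)C(CC)=C[C@@](C)(O)[C@@H]2[C@@H]1[C@H](CC)C(=O)[C@H]2C
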